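**Retrosynthetic overview**

1. Feature: in the seven-membered ring C5–C6–C7–C8–C9–C10(–C4) the carbinols C7 and C9 flank the only methylene, C8, and each is bonded to a quaternary carbon (C6, C10). The two aldehydes that precede them cannot enolise, so C8 is added last as nitromethane by a twofold nitroaldol (C7–C8, C8–C9), followed by denitration and two esterifications.
2. The closure is run on dialdehyde 23, whose C5 and C10 arms are cis on the cyclobutane. The C5/C6/C9/C10 plane is a near mirror plane of that half (its sides differ only in C1=O versus C3–Me), so the aldehyde faces are assigned by a chiral copper catalyst, not by equilibration.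
3. 23 ⇐ triol 21 ⇐ lactone 19: C5–C6 is made by a tethered isobutyrate-enolate aldol from C9–O onto the C5 cyclobutanone (arms cis by construction), then Barton–McCombie deoxygenation at C5.
4. Cyclobutane C4–C5–C11–C10 and ring A form together in an intramolecular vinylketene–alkene [2+2] (C4–C10, C5–C11) of an (S)-5-silyloxy dienoic acid; the C1 carbinol relays chirality and ends as the enone carbonyl.
5. Ring order: cyclobutane with ring A (step 7), a temporary lactone (step 8), the seven-membered carbocycle last (step 13); the acyclic acid comes from a catalytic vinylogous Mukaiyama aldol.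

Key step: step 13

Conventions: target numbering throughout (C1(=O)–C2=C3(Me)–C4; cyclobutane C4–C5–C11–C10; chain C5–C6(Me2)–C7–C8–C9–C10(Me)); on C5 and C10 "syn/anti" means toward/away from the C1–C3 bridge; α/β are the faces of the seven-membered ring turned to C11/C4.

Assumption: the bisphosphoramide of step 2 and the bis(oxazoline) of step 13 are used in the antipodes that give the (S)-carbinols, the sense to be confirmed by MTPA-ester analysis of 6 and on pivalaldehyde as a model.

**Route**

Step 1
Reactants: 1 tert-butyl 3-methylbut-2-enoate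
Product: 3 tert-butyl[(1-tert-butoxy-3-methylbuta-1,3-dien-1-yl)oxy]dimethylsilane, via lithium dienolate 2 (not isolated)
Conditions: LiN(iPr)2, THF, −78 °C; tBuMe2SiCl, DMPU, −78 °C → rt
Reagents that add atoms: tert-butyldimethylsilyl chloride, CC(C)(C)[Si](C)(C)Cl
Why: Kinetic γ-deprotonation of the senecioate gives the cross-conjugated lithium dienolate, which is silylated on oxygen (silyl ketene acetal formation); no stereocentre is formed.

Step 2
Reactants: 3 silyl dienol ether; 4 3-methylbut-2-enal
Product: 6 tert-butyl (2E,5S)-5-hydroxy-3,7-dimethylocta-2,6-dienoate, via trichlorosilyl ether 5 (not isolated)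
Conditions: SiCl4 (1.1 equiv), N,N′-dimethyl-N,N′-bis(3,5-dimethyl-4-oxido-4,5-dihydro-3H-dinaphtho[2,1-d:1′,2′-f][1,3,2]diazaphosphepin-4-yl)pentane-1,5-diamine (5 mol %), CH2Cl2, −78 °C; aq. NaHCO3
Reagents that add atoms: none
Why: Vinylogous Mukaiyama aldol under SiCl4/chiral Lewis-base catalysis, in which the cationic trichlorosilyl–bisphosphoramide complex activates the enal for 1,2-attack by the γ-carbon of the dienol ether to give the E-enoate; the catalyst antipode fixes the aldehyde face and thereby the (S)-carbinol (future C1).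

Step 3
Reactants: 6 hydroxy ester
Product: 7 tert-butyl (2E,5S)-5-(tert-butyldimethylsilyloxy)-3,7-dimethylocta-2,6-dienoate
Conditions: tBuMe2SiCl, imidazole, DMF, rt
Reagents that add atoms: tert-butyldimethylsilyl chloride, CC(C)(C)[Si](C)(C)Cl
Why: Imidazole-mediated silylation of a secondary allylic alcohol, which leaves the stereocentre untouched and gives an oxygen substituent that is a poor leaving group for the later ketene step.

Step 4
Reactants: 7 silyl ether
Product: 8 tert-butyl (2E,5S,6E)-5-(tert-butyldimethylsilyloxy)-8-hydroxy-3,7-dimethylocta-2,6-dienoate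
Conditions: SeO2 (0.3 equiv), tBuOOH, salicylic acid (cat.), CH2Cl2, 0 °C → rt
Reagents that add atoms: selenium dioxide, O=[Se]=O (oxygen donor, turned over by tert-butyl hydroperoxide, CC(C)(C)OO)
Why: SeO2 allylic oxidation (ene reaction, then [2,3]-sigmatropic shift) attacks the electron-rich trisubstituted C6=C7 alkene, not the enoate, and takes the methyl trans to the chain, so the 6E allylic alcohol should result; this geometry later becomes the configuration of C10.

Step 5
Reactants: 8 allylic alcohol; 9 2-methylpropanoyl chloride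
Product: 10 tert-butyl (2E,5S,6E)-5-(tert-butyldimethylsilyloxy)-3,7-dimethyl-8-(2-methylpropanoyloxy)octa-2,6-dienoate
Conditions: pyridine, DMAP (cat.), CH2Cl2, 0 °C
Reagents that add atoms: none
Why: Acylation of a primary allylic alcohol by an acid chloride; the isobutyrate protects C9–O and is the later source of C6, its two methyls and C7.

Step 6
Reactants: 10 diester
Product: 12 (2E,5S,6E)-5-(tert-butyldimethylsilyloxy)-3,7-dimethyl-8-(2-methylpropanoyloxy)octa-2,6-dienoic acid, via trimethylsilyl ester 11 (not isolated)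
Conditions: Me3SiOTf, 2,6-lutidine, CH2Cl2, 0 °C; aq. buffer (pH 5)
Reagents that add atoms: none
Why: Silyl-triflate-mediated cleavage of a tert-butyl ester (loss of isobutene under buffered conditions) spares the silyl ether and the allylic isobutyrate, and the silyl ester is hydrolysed on work-up.

Step 7
Reactants: 12 dienoic acid
Product: 15 bicyclic ketone: 3-methylidene-5-oxobicyclo[3.1.1]heptane core with (1S)-1-OSiMe2tBu on the C5 side, 10-Me syn and 10-CH2OC(O)CHMe2 anti, via acid chloride 13 (not isolated), via vinylketene 14 (not isolated)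
Conditions: 1-chloro-N,N,2-trimethylprop-1-en-1-amine, CH2Cl2, 0 °C → rt; then slow addition to Et3N, toluene, 110 °C (high dilution)
Reagents that add atoms: none
Why: Dehydrochlorination of the α,β-unsaturated acid chloride at the γ-methyl gives a vinylketene that undergoes the intramolecular crossed ketene–alkene [2+2] cycloaddition established for geranic-acid-type chlorides (carbonyl carbon to the alkene CH, ketene α-carbon to the more substituted alkene carbon), closing the cyclobutane (C5–C11, C4–C10) and with it ring A; the suprafacial addition turns the 6E geometry into C10 with Me syn and CH2O anti, and 1,3-allylic strain with that cis methyl holds C1–H in the alkene plane so that the ketene adds anti to the silyloxy group, which sets C4, C10 and C11 in the absolute sense from the (S)-carbinol.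

Step 8
Reactants: 15 bicyclic ketone
Product: 18 xanthate lactone: seven-membered lactone C9–O–C7(=O)–C6Me2–C5 bridging the cyclobutane with C5–OC(=S)SMe syn, via lithium aldolate 16 (not isolated), via lithium xanthate 17 (not isolated)
Conditions: LiN(SiMe3)2, THF, −78 → −30 °C; CS2, DMPU, −78 → 0 °C; MeI
Reagents that add atoms: carbon disulfide, S=C=S; iodomethane, CI
Why: Intramolecular ester-enolate aldol addition onto the strained cyclobutanone, which cannot enolise because both α-carbons are bridgeheads, forms C5–C6; the tether from C9–O reaches only the anti face of C5, which makes the two arms cis, and the tertiary alkoxide is trapped in the same flask as its S-methyl xanthate before retro-aldol can intervene.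

Step 9
Reactants: 18 xanthate lactone
Product: 19 lactone with C5–H syn (C6 anti), 1-OSiMe2tBu and exocyclic C3=CH2 retained
Conditions: Bu3SnH, AIBN (cat.), toluene, 80 °C
Reagents that add atoms: none
Why: Barton–McCombie deoxygenation of a tertiary xanthate that has no β-hydrogen available for Chugaev elimination; the lactone ring holds C6 on the anti side, so the C5 cyclobutyl radical takes hydrogen on the syn face, and the thiocarbonyl group captures stannyl radicals far faster than the isolated 1,1-disubstituted alkene.

Step 10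
Reactants: 19 lactone
Product: 20 diol: C5–CMe2CH2OH (anti), C10–CH2OH (anti), 1-OSiMe2tBu
Conditions: LiAlH4, THF, 0 °C → rt
Reagents that add atoms: none
Why: Hydride reduction of the lactone to the 1,5-diol (C7 and C9 carbinols), to which the silyl ether and the isolated alkene are inert.

Step 11
Reactants: 20 diol
Product: 21 triol (1-OH, 7-OH, 9-OH; exocyclic C3=CH2)
Conditions: Bu4NF, THF, rt
Reagents that add atoms: none
Why: Fluoride-mediated desilylation frees the C1 carbinol without touching the other functions.

Step 12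
Reactants: 21 triol
Product: 23 2-(6-formyl-4,6-dimethyl-2-oxobicyclo[3.1.1]hept-3-en-7-yl)-2-methylpropanal (target numbering: C7 and C9 aldehydes on cis arms; enone C1(=O)–C2=C3), via exo-methylene keto dialdehyde 22 (not isolated)
Conditions: (COCl)2, DMSO, CH2Cl2, −78 °C; Et3N, −78 → 0 °C; then DBU (0.2 equiv), rt
Reagents that add atoms: none
Why: Threefold Swern oxidation activates all three hydroxyls at −78 °C before base is added, so the 1,5-diol gives the dialdehyde without the lactol-to-lactone pathway of a stepwise oxidant, and the β,γ-unsaturated C1 ketone is moved into conjugation by DBU (thermodynamic alkene isomerisation); the C1 stereocentre disappears after its relay and both aldehydes sit on quaternary carbons and cannot epimerise.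

Step 13
Reactants: 23 dialdehyde; 24 nitromethane
Product: 26 (7S,9S)-7,9-dihydroxy-8-nitro tricyclic enone (9-OH α, 7-OH β; C8 epimers), via open nitro alcohol 25 (not isolated)
Conditions: MeNO2 (1.5 equiv), Cu(OAc)2·H2O (10 mol %), 2,2′-(propane-2,2-diyl)bis(3a,8a-dihydro-8H-indeno[1,2-d]oxazole) (inda-BOX, 11 mol %), EtOH, 0 °C → rt
Reagents that add atoms: none
Why: Copper-bound acetate deprotonates nitromethane and the nitronate adds to one copper-coordinated aldehyde (C8–C9, drawn for the less hindered C9 aldehyde), after which the β-nitro alcohol 25 is deprotonated again at C8 and adds to the C7 aldehyde (C7–C8), so nitromethane serves as a one-carbon 1,1-dinucleophile in a twofold Henry reaction. The closest known chemistry is the nitromethane cyclisation of dialdehydes to cyclic 2-nitro-1,3-diols, the Cu(OAc)2/bis(oxazoline) enantioselective Henry reaction of tert-alkyl aldehydes such as pivalaldehyde, and tandem inter–intramolecular nitroaldol reactions under chiral metal catalysis. The closure is 7-exo-trig, but because C5 and C10 are 1,3 on the cyclobutane and hold the arms cis it has the geometry of a six-membered closure. The substrate cannot choose the aldehyde faces itself, since the two sides of the C5/C6/C9/C10 plane differ only in C1=O versus C3–Me several bonds away and an equilibrating base would give the two trans diols in equal amounts; the ligand therefore assigns each face as for a tert-alkyl aldehyde, and the same topicity at both carbinols (7S,9S) corresponds to the 7,9-trans diol with 9-OH on the C11 face and 7-OH on the C4 face. C8 forms as an epimer mixture that the next step removes. The step needs kinetic control (acetate as the only base, no free amine, rt or below) so that retro-nitroaldol does not scramble the carbinols; the two non-enolisable aldehydes and the β,β-disubstituted enone, a poor nitronate acceptor, secure chemoselectivity, and the limited amount of nitromethane leaves the second aldehyde to the internal nitronate.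

Step 14
Reactants: 26 nitro diol
Product: 27 (7R,9R)-7,9-dihydroxy tricyclic enone (trans diol)
Conditions: Bu3SnH (5 equiv), AIBN (portionwise), toluene, 110 °C
Reagents that add atoms: none
Why: Radical denitration, in which the stannyl radical adds to the nitro group, the C8–N bond cleaves and the secondary C8 radical takes hydrogen from the stannane; C8 becomes CH2 so its epimers converge, and this radical is not adjacent to the cyclobutane, so no cyclobutylcarbinyl opening can follow.

Step 15
Reactants: 27 diol; 28 tiglic acid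
Product: 30 9-O-[(E)-2-methylbut-2-enoyl] 7-ol, via mixed anhydride 29 (not isolated)
Conditions: 28 (1.05 equiv), 2,4,6-trichlorobenzoyl chloride, Et3N, toluene, rt; then 27, DMAP, 0 °C → rt
Reagents that add atoms: none
Why: Yamaguchi esterification through the mixed anhydride and the acyl-pyridinium ion, in which one equivalent of the α-branched acyl donor should take the C9 carbinol, whose quaternary neighbour C10 is tied back in the cyclobutane, before the C7 carbinol flanked by the gem-dimethyl group; the tiglate geometry is the thermodynamically stable one and should not isomerise.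

Step 16
Reactants: 30 mono-tiglate; 31 3-methylbut-2-enoyl chloride
Product: 32 CNP0277258.1
Conditions: 31 (3 equiv), DMAP, pyridine, CH2Cl2, 0 → 40 °C
Reagents that add atoms: none
Why: DMAP-catalysed acylation of the remaining hindered C7 carbinol by the unbranched senecioyl chloride, with pyridine instead of a trialkylamine so that the acid chloride is not drawn off as a vinylketene and the acyl group stays conjugated.

**Compound list**

1 | tert-butyl 3-methylbut-2-enoate | CC(C)=CC(=O)OC(C)(C)C | starting material
2 | lithium 1-tert-butoxy-3-methylbuta-1,3-dien-1-olate | [Li+].[O-]C(OC(C)(C)C)=CC(C)=C | intermediate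
3 | tert-butyl[(1-tert-butoxy-3-methylbuta-1,3-dien-1-yl)oxy]dimethylsilane | C=C(C)C=C(OC(C)(C)C)O[Si](C)(C)C(C)(C)C | intermediate
4 | 3-methylbut-2-enal | CC(C)=CC=O | starting material
5 | tert-butyl (2E,5S)-3,7-dimethyl-5-(trichlorosilyloxy)octa-2,6-dienoate | CC(C)=C[C@@H](O[Si](Cl)(Cl)Cl)C/C(C)=C/C(=O)OC(C)(C)C | intermediate
6 | tert-butyl (2E,5S)-5-hydroxy-3,7-dimethylocta-2,6-dienoate | CC(C)=C[C@@H](O)C/C(C)=C/C(=O)OC(C)(C)C | intermediate
7 | tert-butyl (2E,5S)-5-(tert-butyldimethylsilyloxy)-3,7-dimethylocta-2,6-dienoate | CC(C)=C[C@@H](O[Si](C)(C)C(C)(C)C)C/C(C)=C/C(=O)OC(C)(C)C | intermediate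
8 | tert-butyl (2E,5S,6E)-5-(tert-butyldimethylsilyloxy)-8-hydroxy-3,7-dimethylocta-2,6-dienoate | OC/C(C)=C/[C@@H](O[Si](C)(C)C(C)(C)C)C/C(C)=C/C(=O)OC(C)(C)C | intermediate
9 | 2-methylpropanoyl chloride | CC(C)C(Cl)=O | starting material
10 | tert-butyl (2E,5S,6E)-5-(tert-butyldimethylsilyloxy)-3,7-dimethyl-8-(2-methylpropanoyloxy)octa-2,6-dienoate | CC(C)C(=O)OC/C(C)=C/[C@@H](O[Si](C)(C)C(C)(C)C)C/C(C)=C/C(=O)OC(C)(C)C | intermediate
11 | trimethylsilyl ester of acid 12 | CC(C)C(=O)OC/C(C)=C/[C@@H](O[Si](C)(C)C(C)(C)C)C/C(C)=C/C(=O)O[Si](C)(C)C | intermediate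
12 | (2E,5S,6E)-5-(tert-butyldimethylsilyloxy)-3,7-dimethyl-8-(2-methylpropanoyloxy)octa-2,6-dienoic acid | CC(C)C(=O)OC/C(C)=C/[C@@H](O[Si](C)(C)C(C)(C)C)C/C(C)=C/C(=O)O | intermediate
13 | acid chloride of 12 | CC(C)C(=O)OC/C(C)=C/[C@@H](O[Si](C)(C)C(C)(C)C)C/C(C)=C/C(Cl)=O | intermediate
14 | vinylketene, (5S,6E)-5-(tert-butyldimethylsilyloxy)-7-methyl-3-methylidene-8-(2-methylpropanoyloxy)octa-1,6-dien-1-one | CC(C)C(=O)OC/C(C)=C/[C@@H](O[Si](C)(C)C(C)(C)C)CC(=C)C=C=O | intermediate
15 | bicyclic ketone: 3-methylidene-5-oxobicyclo[3.1.1]heptane (target numbering), (1S)-1-OSiMe2tBu on the C5 side, 10-Me syn, 10-CH2OC(O)CHMe2 anti | O=C1[C@H]2[C@@H](O[Si](C)(C)C(C)(C)C)CC(=C)[C@@H]1[C@]2(COC(=O)C(C)C)C | intermediate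
16 | lithium aldolate: lactone C9–O–C7(=O)–C6Me2–C5 with C5–OLi syn | O=C1C(C)(C)[C@]2([O-])[C@H]3[C@@H](O[Si](C)(C)C(C)(C)C)CC(=C)[C@@H]2[C@@]3(C)CO1.[Li+] | intermediate
17 | lithium O-(C5) dithiocarbonate of the lactone | O=C1C(C)(C)[C@]2(OC(=S)[S-])[C@H]3[C@@H](O[Si](C)(C)C(C)(C)C)CC(=C)[C@@H]2[C@@]3(C)CO1.[Li+] | intermediate
18 | S-methyl xanthate of the C5 tertiary alcohol (lactone) | O=C1C(C)(C)[C@]2(OC(=S)SC)[C@H]3[C@@H](O[Si](C)(C)C(C)(C)C)CC(=C)[C@@H]2[C@@]3(C)CO1 | intermediate
19 | lactone with C5–H syn, 1-OSiMe2tBu, C3=CH2 | O=C1C(C)(C)[C@@H]2[C@H]3[C@@H](O[Si](C)(C)C(C)(C)C)CC(=C)[C@@H]2[C@@]3(C)CO1 | intermediate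
20 | 7,9-diol with 1-OSiMe2tBu (C5–CMe2CH2OH anti, C10–CH2OH anti) | OCC(C)(C)[C@@H]1[C@H]2[C@@H](O[Si](C)(C)C(C)(C)C)CC(=C)[C@@H]1[C@@]2(C)CO | intermediate
21 | 1,7,9-triol with exocyclic C3=CH2 | OCC(C)(C)[C@@H]1[C@H]2[C@@H](O)CC(=C)[C@@H]1[C@@]2(C)CO | intermediate
22 | exo-methylene keto dialdehyde (C1 ketone, C3=CH2, C7 and C9 aldehydes) | O=CC(C)(C)[C@@H]1[C@H]2C(=O)CC(=C)[C@@H]1[C@@]2(C)C=O | intermediate
23 | 2-(6-formyl-4,6-dimethyl-2-oxobicyclo[3.1.1]hept-3-en-7-yl)-2-methylpropanal (enone C7,C9-dialdehyde, arms cis) | O=CC(C)(C)[C@@H]1[C@H]2C(=O)C=C(C)[C@@H]1[C@@]2(C)C=O | intermediate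
24 | nitromethane | C[N+](=O)[O-] | starting material
25 | open nitro alcohol: (9S)-9-hydroxy-8-nitro adduct at the C9 aldehyde, C7 aldehyde free | O=CC(C)(C)[C@@H]1[C@H]2C(=O)C=C(C)[C@@H]1[C@@]2(C)[C@H](O)C[N+](=O)[O-] | intermediate
26 | (7S,9S)-7,9-dihydroxy-8-nitro tricyclic enone (C8 epimers) | O[C@@H]1C([N+](=O)[O-])[C@@H](O)C(C)(C)[C@@H]2[C@H]3C(=O)C=C(C)[C@@H]2[C@]31C | intermediate
27 | (7R,9R)-7,9-dihydroxy tricyclic enone | O[C@@H]1C[C@@H](O)C(C)(C)[C@@H]2[C@H]3C(=O)C=C(C)[C@@H]2[C@]31C | intermediate
28 | tiglic acid, (E)-2-methylbut-2-enoic acid | C/C=C(\C)C(=O)O | starting material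
29 | (E)-2-methylbut-2-enoic 2,4,6-trichlorobenzoic anhydride | C/C=C(\C)C(=O)OC(=O)c1c(Cl)cc(Cl)cc1Cl | intermediate
30 | 9-O-tigloyl 7-ol | C/C=C(\C)C(=O)O[C@@H]1C[C@@H](O)C(C)(C)[C@@H]2[C@H]3C(=O)C=C(C)[C@@H]2[C@]31C | intermediate
31 | 3-methylbut-2-enoyl chloride | CC(C)=CC(Cl)=O | starting material
32 | CNP0277258.1, 9-O-tigloyl 7-O-senecioyl diester | C/C=C(\C)C(=O)O[C@@H]1C[C@@H](OC(=O)C=C(C)C)C(C)(C)[C@@H]2[C@H]3C(=O)C=C(C)[C@@H]2[C@]31C | target

**Step count and risks**

Total steps: 16. Longest linear sequence: 16 steps (1 → 32); 4, 9, 24, 28 and 31 enter as purchased materials.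

Steps most likely to fail:

1. Step 13. The ring-closing addition may escape the catalyst (the internal nitronate choosing the C7 aldehyde face by ring strain), or retro-nitroaldol may erase the face selection, so that cis diols or the other trans diol are carried along. Fallback, from 23 back to 27: the reaction is stopped after the intermolecular addition (1.05 equiv MeNO2, −20 °C) and open adduct 25 is isolated. Its hydroxyl is capped (Et3SiOTf, 2,6-lutidine) to give the 9-O-triethylsilyl nitro aldehyde F1, which can no longer revert at C9. Catalytic tetramethylguanidine in THF then closes the ring to the 8-nitro-9-silyloxy-7-ol F2 (C7 and C8 epimers), and Bu3SnH/AIBN gives the 9-silyloxy-7-ol F3. The periodinane DMP oxidises the only free carbinol to the 9-silyloxy-7-ketone F4, and HF·pyridine frees the 9-hydroxy-7-ketone F5. Me4NBH(OAc)3 (MeCN/AcOH, −20 °C) then delivers hydride from the C9 alkoxyborohydride to the same face of C7 (1,3-anti reduction), which should give trans diol 27 whatever the C7 configuration of F2 was, without touching the enone.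

2. Step 14. Homolysis of the secondary C8–N bond is slow, and in that time stannyl radicals can add to the enone oxygen; the resulting allylic radical is cyclobutylcarbinyl at C4 and C11 and would open the four-membered ring. Fallback, from 26 back to 27: the enone is masked before the radical step. Luche reduction (NaBH4, CeCl3·7H2O, MeOH, −40 °C) gives the allylic alcohol nitro triol F6, denitration under the conditions of step 14 gives the triol F7, and MnO2 in CH2Cl2 re-oxidises only the allylic C1 carbinol to return 27.

3. Step 15. Discrimination between two neopentylic secondary carbinols may be poor, leading to over-acylation and the C7 regioisomer. Fallback, from 27 to 32: site selection is handed to the more size-sensitive silylation. tBuMe2SiOTf (1.05 equiv) with 2,6-lutidine at −78 °C gives the 9-O-silyl 7-ol F8, senecioylation with 31 and DMAP gives the 9-O-silyl 7-senecioate F9, HF·pyridine gives the 7-senecioate 9-ol F10, and Yamaguchi esterification with 28 then gives 32.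

Further compounds
F1 | step 13 | 9-O-triethylsilyl ether of open nitro alcohol 25 | O=CC(C)(C)[C@@H]1[C@H]2C(=O)C=C(C)[C@@H]1[C@@]2(C)[C@H](O[Si](CC)(CC)CC)C[N+](=O)[O-]
F2 | step 13 | 8-nitro-9-(triethylsilyloxy) tricyclic enone 7-ol (C7 and C8 epimers) | CC[Si](CC)(CC)O[C@@H]1C([N+](=O)[O-])C(O)C(C)(C)[C@@H]2[C@H]3C(=O)C=C(C)[C@@H]2[C@]31C
F3 | step 13 | 9-(triethylsilyloxy) tricyclic enone 7-ol (C7 epimers) | CC[Si](CC)(CC)O[C@@H]1CC(O)C(C)(C)[C@@H]2[C@H]3C(=O)C=C(C)[C@@H]2[C@]31C
F4 | step 13 | 9-(triethylsilyloxy) tricyclic 1,7-dione | CC[Si](CC)(CC)O[C@@H]1CC(=O)C(C)(C)[C@@H]2[C@H]3C(=O)C=C(C)[C@@H]2[C@]31C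
F5 | step 13 | (9R)-9-hydroxy tricyclic 1,7-dione | O[C@@H]1CC(=O)C(C)(C)[C@@H]2[C@H]3C(=O)C=C(C)[C@@H]2[C@]31C
F6 | step 14 | 8-nitro-1,7,9-triol (C1 allylic alcohol, OH expected on the C10 side) | O[C@@H]1C([N+](=O)[O-])[C@@H](O)C(C)(C)[C@@H]2[C@H]3[C@H](O)C=C(C)[C@@H]2[C@]31C
F7 | step 14 | 1,7,9-triol (C1 allylic alcohol) | O[C@@H]1C[C@@H](O)C(C)(C)[C@@H]2[C@H]3[C@H](O)C=C(C)[C@@H]2[C@]31C
F8 | step 15 | 9-O-(tert-butyldimethylsilyl) 7-ol | CC(C)(C)[Si](C)(C)O[C@@H]1C[C@@H](O)C(C)(C)[C@@H]2[C@H]3C(=O)C=C(C)[C@@H]2[C@]31C
F9 | step 15 | 9-O-(tert-butyldimethylsilyl) 7-O-(3-methylbut-2-enoyl) diol derivative | CC(C)(C)[Si](C)(C)O[C@@H]1C[C@@H](OC(=O)C=C(C)C)C(C)(C)[C@@H]2[C@H]3C(=O)C=C(C)[C@@H]2[C@]31C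
F10 | step 15 | 7-O-(3-methylbut-2-enoyl) 9-ol | O[C@@H]1C[C@@H](OC(=O)C=C(C)C)C(C)(C)[C@@H]2[C@H]3C(=O)C=C(C)[C@@H]2[C@]31C
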